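## Retrosynthetic overview

1. Target 23 ⇐ 12‑O‑methyl quinone 22 ⇐ arene lactone 21; the 11,12,14‑trimethoxyarene is oxidised with CAN and all O‑protecting groups fall in one BCl3 step at the end.
2. Key disconnection: ring B (C5–C6–C7–C8–C9–C10) and the C20(=O)–O7 lactone arise together from the seven‑membered carbocycle C5–C6–C7–C8–C9–C20–C10 of aryl enone 18, by a bromonium‑triggered 1,2‑shift of aryl carbon C9 from C20 to C10 (ring contraction 7→6).
3. Enabling feature: O7 on benzylic C7 is 1,4 to the C20 ketone through the arene bond C8=C9. It closes a five‑membered hemiketal ring (C7–C8–C9–C20–O7) that bridges the seven‑membered ring into an 8‑oxabicyclo[3.2.1]octene. There the C20–C9 bond is parallel to the p‑orbital at C10 of the C1=C10 alkene, and the same O7–C20 unit ends as the lactone.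
4. 18 ⇐ anionic O→C acyl transfer in unsaturated δ‑lactone 16 (C9–Li onto C20); ring A ⇐ Diels–Alder of methacrolein with dihydropyran diene 11 (C4 and C5 relayed from C6); 11 ⇐ enyne ring‑closing metathesis; C6/C7 ⇐ reagent‑controlled syn‑alkoxyallylation of aldehyde 6.
5. Ring order: ring C (bought arene) → pyran ring with O7/C20 (step 7) → ring A (step 8) → seven‑membered ring (step 12) → ring B and lactone (step 13) → quinone (step 15).

Key step: step 13

Remark (numbering): atoms carry the abietane numbers of the target (ring A C1–C5, C10; ring B C5–C10; ring C C8, C9, C11–C14; C19 = CH2O on C4; C20 = lactone carbonyl); α/β refer to the usual drawing with C20 β. Ar = 2‑bromo‑5‑isopropyl‑3,4,6‑trimethoxyphenyl.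
Remark (assumption): allyl methoxymethyl ether 7 is taken as a catalogue compound, and formylation of 4 is assumed to follow the para‑to‑OMe preference of 1,2,4‑trimethoxybenzenes.

## Route

Step 1
Reactants: 1 1,2,4‑trimethoxybenzene; 2 acetone
Product: 3 2‑(2,3,6‑trimethoxyphenyl)propan‑2‑ol
Conditions: n‑BuLi, THF, 0 °C; then 2, −78 °C → rt; H2O
Reagents that add atoms: none
Why: Directed ortho‑lithiation of 1 at C3, the position flanked by two methoxy groups, followed by 1,2‑addition of the aryllithium to acetone should give the tertiary benzylic alcohol.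

Step 2
Reactants: 3 2‑(2,3,6‑trimethoxyphenyl)propan‑2‑ol
Product: 4 2‑isopropyl‑1,3,4‑trimethoxybenzene
Conditions: Et3SiH, TFA, CH2Cl2, 0 °C → rt
Reagents that add atoms: none
Why: Ionic hydrogenation: TFA ionises the tertiary benzylic alcohol to a cation stabilised by two ortho methoxy groups, which takes hydride from Et3SiH.

Step 3
Reactants: 4 2‑isopropyl‑1,3,4‑trimethoxybenzene
Product: 5 3‑isopropyl‑2,4,5‑trimethoxybenzaldehyde
Conditions: Cl2CHOMe, TiCl4, CH2Cl2, −78 → 0 °C; H2O
Reagents that add atoms: dichloromethyl methyl ether (COC(Cl)Cl)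
Why: Rieche formylation (Friedel–Crafts type) should attack C6 of 4, ortho to the 1‑OMe and para to the 3‑OMe (future C8), rather than the position para to the isopropyl group.

Step 4
Reactants: 5 3‑isopropyl‑2,4,5‑trimethoxybenzaldehyde
Product: 6 2‑bromo‑5‑isopropyl‑3,4,6‑trimethoxybenzaldehyde
Conditions: NBS, MeCN, rt
Reagents that add atoms: N‑bromosuccinimide (O=C1CCC(=O)N1Br)
Why: Electrophilic aromatic bromination can only occur at the last free ring position (future C9), which is activated by its ortho methoxy group.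

Step 5
Reactants: 6 2‑bromo‑5‑isopropyl‑3,4,6‑trimethoxybenzaldehyde; 7 allyl methoxymethyl ether
Product: 8 (1R,2R)‑1‑Ar‑2‑(methoxymethoxy)but‑3‑en‑1‑ol
Conditions: 7, s‑BuLi, THF, −78 °C; (−)‑Ipc2BOMe [from (+)‑α‑pinene]; BF3·OEt2; then 6, −78 °C; NaOH, H2O2
Reagents that add atoms: none
Why: Brown asymmetric alkoxyallylboration: the (Z)‑γ‑(methoxymethoxy)allyl‑diisopinocampheylborane adds through a chair transition state to the Si face of the aldehyde, the Z geometry giving the syn diol monoether and the auxiliary setting C7 (R) and C6 (R) by reagent control.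

Step 6
Reactants: 8 (1R,2R)‑1‑Ar‑2‑(methoxymethoxy)but‑3‑en‑1‑ol; 9 propargyl bromide
Product: 10 (1R,2R)‑1‑Ar‑2‑(methoxymethoxy)‑1‑(prop‑2‑yn‑1‑yloxy)but‑3‑ene
Conditions: NaH, n‑Bu4NI (cat.), THF/DMF, 0 °C → rt
Reagents that add atoms: none
Why: Williamson etherification (SN2) of the secondary benzylic alkoxide with the primary propargylic bromide; no stereocentre is touched.

Step 7
Reactants: 10 (1R,2R)‑1‑Ar‑2‑(methoxymethoxy)‑1‑(prop‑2‑yn‑1‑yloxy)but‑3‑ene
Product: 11 (2R,3R)‑2‑Ar‑3‑(methoxymethoxy)‑5‑vinyl‑3,6‑dihydro‑2H‑pyran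
Conditions: Grubbs II (5 mol %), ethylene (1 atm), CH2Cl2, 40 °C
Reagents that add atoms: none
Why: Ring‑closing enyne metathesis (exo mode) joins alkene carbon C5 to alkyne carbon C10 and gives the six‑membered dihydropyran carrying the 1,3‑diene C5=C10–C1=C2.

Step 8
Reactants: 11 (2R,3R)‑2‑Ar‑3‑(methoxymethoxy)‑5‑vinyl‑3,6‑dihydro‑2H‑pyran; 12 methacrolein
Product: 13 3‑Ar‑4‑(methoxymethoxy)‑5‑methyl‑3,4,4a,5,6,7‑hexahydro‑1H‑isochromene‑5‑carbaldehyde (4α‑Me, 4β‑CHO, 5α‑H, 6α‑OMOM, 7β‑O; C1=C10)
Conditions: Me2AlCl (30 mol %), CH2Cl2, −78 → −30 °C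
Reagents that add atoms: none
Why: Lewis acid catalysed Diels–Alder reaction: the β‑carbon of methacrolein bonds to the unhindered vinyl terminus C2 and the α‑carbon to C5 (the "ortho" mode of 1‑vinylcycloalkenes), the dienophile approaches anti to the pseudoaxial 6‑OMOM group (sets 5α‑H) and the formyl group sits endo (sets C4 with CHO cis to C6), so C4 and C5 are relayed from C6.

Step 9
Reactants: 13 Diels–Alder aldehyde
Product: 14 the corresponding primary alcohol (C19–OH)
Conditions: NaBH4, MeOH, 0 °C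
Reagents that add atoms: none
Why: Hydride reduction of the neopentyl aldehyde; no stereocentre changes.

Step 10
Reactants: 14 primary alcohol
Product: 15 6α,19‑bis(methoxymethyl) ether (3‑Ar‑4‑(methoxymethoxy)‑5‑(methoxymethoxymethyl)‑5‑methyl‑3,4,4a,5,6,7‑hexahydro‑1H‑isochromene)
Conditions: MOMCl, i‑Pr2NEt, CH2Cl2, 0 °C → rt
Reagents that add atoms: chloromethyl methyl ether (COCCl)
Why: O‑Alkylation of the primary alcohol gives a MOM ether that should survive the Cr(VI), organolithium and NBS steps and leave together with the 6‑O‑MOM group at the end.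

Step 11
Reactants: 15 bis‑MOM ether
Product: 16 α,β‑unsaturated δ‑lactone (the corresponding 1H‑isochromen‑1‑one; C20=O, C1=C10)
Conditions: CrO3·3,5‑dimethylpyrazole, CH2Cl2, −20 °C
Reagents that add atoms: chromium trioxide (O=[Cr](=O)=O)
Why: Allylic oxidation of a 3,6‑dihydro‑2H‑pyran to the 5,6‑dihydro‑2H‑pyran‑2‑one: Cr(VI) should attack the CH2 (C20) that is both allylic and α to the ring oxygen in preference to the merely allylic C2 and the hindered benzylic C7–H.

Step 12
Reactants: 16 α,β‑unsaturated δ‑lactone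
Product: 18 seven‑membered 7β‑hydroxy aryl enone (20‑oxo‑9(10→20)abeo‑abieta‑1(10),8,11,13‑tetraene; 6α‑OMOM; 19‑OMOM; 11,12,14‑OMe), via bridged lithium hemiketal alkoxide 17 (not isolated)
Conditions: t‑BuLi (2.1 equiv), THF, −100 → −78 °C; H2O
Reagents that add atoms: none
Why: Parham‑type bromine–lithium exchange (faster than addition to the lactone at −100 °C) gives the C9 aryllithium, which adds to the lactone carbonyl C20 through a five‑membered transition state, and opening of the O7–C20 bond of the tetrahedral intermediate (anionic O→C acyl transfer) leaves the seven‑membered aryl enone with free 7β‑OH and all stereocentres untouched.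

Step 13
Reactants: 18 seven‑membered 7β‑hydroxy aryl enone
Product: 20 1β‑bromo‑6α,19‑bis(methoxymethoxy)‑11,12,14‑trimethoxyabieta‑8,11,13‑trien‑20,7β‑olide, via bridged hemiketal 19 (not isolated)
Conditions: NBS (1.1 equiv), NaHCO3, CH2Cl2, −40 → 0 °C
Reagents that add atoms: N‑bromosuccinimide (O=C1CCC(=O)N1Br)
Why: Proposed new method: ring–chain tautomerism of 18 puts O7 on the C20 carbonyl (5‑exo‑trig) to give hemiketal 19, an 8‑oxabicyclo[3.2.1]octene whose allylic‑ketal alkene C1=C10 is the only nucleophilic π‑bond (the enone form is inert to Br+); bromonium formation on the β‑face at C1 and antiperiplanar, suprafacial 1,2‑shift of the electron‑rich aryl carbon C9 from C20 to C10 contracts the seven‑membered carbocycle to ring B while the O7–C20(OH) unit collapses to the δ‑lactone. The closest known reaction types are the halonium‑induced semipinacol rearrangement of allylic alcohols and the 1,2‑aryl shift of α‑halo aryl ketals to arylacetic esters. Ring B is closed by the [1,2]‑shift itself (ring contraction 7→6), and the lactone by re‑formation of the carbonyl at C20 with O7 already attached. C10 is set by the bridged geometry, that is, relayed from C7 (step 5) and C5 (step 8): C9 can only reach the α‑face of C10, which gives the 5α‑H/10β‑C20 trans arrangement, and C1 (β‑Br from anti addition) is erased in step 14. The step needs chemoselectivity for the alkene over the benzylic alcohol and the arene (no free aryl C–H; buffered, low temperature) and migration of C9 rather than O7 or OH, which is secured because only the C20–C9 bond overlaps with the developing p‑orbital at C10.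

Step 14
Reactants: 20 1β‑bromo lactone
Product: 21 6α,19‑bis(methoxymethoxy)‑11,12,14‑trimethoxyabieta‑8,11,13‑trien‑20,7β‑olide
Conditions: Bu3SnH (0.5 M), AIBN (cat.), PhMe, 80 °C
Reagents that add atoms: none
Why: Radical‑chain reduction of the secondary bromide, with Bu3SnH kept concentrated so that the C1 radical is quenched before any 1,2‑aryl or 1,2‑acyl shift; C1 becomes CH2.

Step 15
Reactants: 21 arene lactone
Product: 22 12‑methoxy‑6α,19‑bis(methoxymethoxy)‑11,14‑dioxoabieta‑8,12‑dien‑20,7β‑olide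
Conditions: (NH4)2Ce(NO3)6, MeCN/H2O, 0 °C
Reagents that add atoms: water (O)
Why: CAN oxidative demethylation: two one‑electron oxidations of the para‑related 11,14‑dimethoxyarene, attack of water and loss of two MeOH should give the p‑quinone, with the 12‑OMe, the lactone and the MOM groups retained.

Step 16
Reactants: 22 methoxy quinone
Product: 23 target, 6α,12,19‑trihydroxy‑11,14‑dioxoabieta‑8,12‑dien‑20,7β‑olide
Conditions: BCl3, CH2Cl2, −78 → 0 °C; H2O
Reagents that add atoms: none
Why: Lewis acid ether cleavage: BCl3 chelated to the C11 carbonyl removes the vinylogous methyl ester at O12 and cleaves both MOM acetals, while the bridged lactone and the now electron‑poor benzylic C7–O bond should survive at low temperature.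

## Compound list

1 | 1,2,4‑trimethoxybenzene | COc1ccc(OC)c(OC)c1 | starting material
2 | acetone | CC(C)=O | starting material
3 | 2‑(2,3,6‑trimethoxyphenyl)propan‑2‑ol | COc1ccc(OC)c(C(C)(C)O)c1OC | intermediate
4 | 2‑isopropyl‑1,3,4‑trimethoxybenzene | COc1ccc(OC)c(C(C)C)c1OC | intermediate
5 | 3‑isopropyl‑2,4,5‑trimethoxybenzaldehyde | COc1cc(C=O)c(OC)c(C(C)C)c1OC | intermediate
6 | 2‑bromo‑5‑isopropyl‑3,4,6‑trimethoxybenzaldehyde | COc1c(Br)c(C=O)c(OC)c(C(C)C)c1OC | intermediate
7 | allyl methoxymethyl ether, 3‑(methoxymethoxy)prop‑1‑ene | C=CCOCOC | starting material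
8 | (1R,2R)‑1‑(2‑bromo‑5‑isopropyl‑3,4,6‑trimethoxyphenyl)‑2‑(methoxymethoxy)but‑3‑en‑1‑ol | COc1c(C(C)C)c(OC)c(OC)c(Br)c1[C@@H](O)[C@H](OCOC)C=C | intermediate
9 | propargyl bromide, 3‑bromoprop‑1‑yne | BrCC#C | starting material
10 | O7‑propargyl ether of 8, (1R,2R)‑1‑Ar‑2‑(methoxymethoxy)‑1‑(prop‑2‑yn‑1‑yloxy)but‑3‑ene | COc1c(C(C)C)c(OC)c(OC)c(Br)c1[C@@H](OCC#C)[C@H](OCOC)C=C | intermediate
11 | (2R,3R)‑2‑Ar‑3‑(methoxymethoxy)‑5‑vinyl‑3,6‑dihydro‑2H‑pyran (2,3‑cis) | COc1c(C(C)C)c(OC)c(OC)c(Br)c1[C@H]1OCC(C=C)=C[C@H]1OCOC | intermediate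
12 | methacrolein | C=C(C)C=O | starting material
13 | Diels–Alder adduct, 3‑Ar‑4‑(methoxymethoxy)‑5‑methyl‑3,4,4a,5,6,7‑hexahydro‑1H‑isochromene‑5‑carbaldehyde (4α‑Me, 4β‑CHO, 5α‑H, 6α‑OMOM, 7β‑O, C1=C10) | COc1c(C(C)C)c(OC)c(OC)c(Br)c1[C@H]1OCC2=CCC[C@](C)(C=O)[C@@H]2[C@H]1OCOC | intermediate
14 | primary alcohol from 13 (C19–OH) | COc1c(C(C)C)c(OC)c(OC)c(Br)c1[C@H]1OCC2=CCC[C@](C)(CO)[C@@H]2[C@H]1OCOC | intermediate
15 | 6α,19‑bis‑MOM ether, cyclic allylic ether O7–C20H2 | COc1c(C(C)C)c(OC)c(OC)c(Br)c1[C@H]1OCC2=CCC[C@](C)(COCOC)[C@@H]2[C@H]1OCOC | intermediate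
16 | α,β‑unsaturated δ‑lactone (O7–C20(=O)–C10=C1), aryl bromide | COc1c(C(C)C)c(OC)c(OC)c(Br)c1[C@H]1OC(=O)C2=CCC[C@](C)(COCOC)[C@@H]2[C@H]1OCOC | intermediate
17 | bridged lithium hemiketal alkoxide (O7–C20(OLi)–C9), not isolated | COc1c(C(C)C)c(OC)c(OC)c2c1[C@H]1O[C@]2(O[Li])C3=CCC[C@](C)(COCOC)[C@@H]3[C@H]1OCOC | intermediate
18 | seven‑membered 7β‑hydroxy aryl enone: 7β‑hydroxy‑6α,19‑bis(methoxymethoxy)‑11,12,14‑trimethoxy‑9(10→20)abeo‑abieta‑1(10),8,11,13‑tetraen‑20‑one (5α‑H) | COc1c(C(C)C)c(OC)c(OC)c2c1[C@@H](O)[C@H](OCOC)[C@@H]1C(=CCC[C@]1(C)COCOC)C2=O | intermediate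
19 | bridged hemiketal tautomer of 18 (8‑oxabicyclo[3.2.1]octene, O7–C20(OH)), not isolated | COc1c(C(C)C)c(OC)c(OC)c2c1[C@H]1O[C@]2(O)C3=CCC[C@](C)(COCOC)[C@@H]3[C@H]1OCOC | intermediate
20 | 1β‑bromo‑6α,19‑bis(methoxymethoxy)‑11,12,14‑trimethoxyabieta‑8,11,13‑trien‑20,7β‑olide | COc1c(C(C)C)c(OC)c(OC)c2c1[C@H]1OC(=O)[C@@]23[C@H](Br)CC[C@](C)(COCOC)[C@@H]3[C@H]1OCOC | intermediate
21 | 6α,19‑bis(methoxymethoxy)‑11,12,14‑trimethoxyabieta‑8,11,13‑trien‑20,7β‑olide | COc1c(C(C)C)c(OC)c(OC)c2c1[C@H]1OC(=O)[C@@]23CCC[C@](C)(COCOC)[C@@H]3[C@H]1OCOC | intermediate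
22 | 12‑methoxy‑6α,19‑bis(methoxymethoxy)‑11,14‑dioxoabieta‑8,12‑dien‑20,7β‑olide | CC(C)C1=C(OC)C(=O)C2=C(C1=O)[C@H]1OC(=O)[C@@]23CCC[C@](C)(COCOC)[C@@H]3[C@H]1OCOC | intermediate
23 | 6α,12,19‑trihydroxy‑11,14‑dioxoabieta‑8,12‑dien‑20,7β‑olide | CC(C)C1=C(O)C(=O)C2=C(C1=O)[C@H]1OC(=O)[C@@]23CCC[C@](C)(CO)[C@@H]3[C@H]1O | target

## Step count and risks

Total step count: 16. Longest linear sequence: 16 steps (from 1,2,4‑trimethoxybenzene).

**Step 13 (proposed new method).** The hemiketal tautomer may be too sparsely populated, or bromination may be diverted into oxidation of the benzylic alcohol or of the arene, so that no migration takes place. The fallback uses the known halonium‑induced semipinacol rearrangement of an allylic alcohol and sets out from 18. Luche reduction (NaBH4, CeCl3, MeOH) should give the allylic diol F1 (either C20 epimer converges). NBS should then trigger the 1,2‑shift of C9 from the secondary carbinol C20 to C10 with ring contraction to the 1β‑bromo C20 aldehyde, which O7 traps as the bridged bromo lactol F2 (one anomer drawn). TEMPO/PhI(OAc)2 oxidation of the lactol comes back to the route at 20.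

**Step 8.** Regio‑, endo‑ or facial selectivity may be poor with the α‑branched dienophile, or the Lewis acid may ionise the benzylic ring ether. The fallback sets out from 11 and builds the quaternary centre in two stages. Diels–Alder reaction with acrolein (more reactive and more reliably "ortho" and endo) should give the acrolein adduct F3. C‑Methylation of its aldehyde enolate (KOt‑Bu, MeI), from the α‑face anti to the ring‑fusion substituent C6, comes back to the route at 13.

**Step 12.** γ‑Deprotonation of the unsaturated lactone, intermolecular addition of the alkyllithium or incomplete acyl transfer may compete with the intramolecular attack. The fallback sets out from 16. Aminolysis with Me(MeO)NH·HCl/i‑PrMgCl should open the lactone to the hydroxy Weinreb amide F4. Treatment with t‑BuLi (3 equiv: O–H deprotonation, then Br/Li exchange) should close the seven‑membered ring directly by Parham‑type addition to the amide, whose chelated tetrahedral intermediate prevents over‑addition, and work‑up comes back to the route at 18.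

Further compounds

F1 | step 13 | allylic diol from 18 (C20–OH, 7β‑OH; C1=C10 retained) | COc1c(C(C)C)c(OC)c(OC)c2c1[C@@H](O)[C@H](OCOC)[C@@H]1C(=CCC[C@]1(C)COCOC)[C@@H]2O
F2 | step 13 | 1β‑bromo lactol (20‑hydroxy‑20,7β‑epoxy bridge; ring B six‑membered) | COc1c(C(C)C)c(OC)c(OC)c2c1[C@H]1O[C@@H](O)[C@@]23[C@H](Br)CC[C@](C)(COCOC)[C@@H]3[C@H]1OCOC
F3 | step 8 | acrolein Diels–Alder adduct (4β‑CHO, 4α‑H, 5α‑H) | COc1c(C(C)C)c(OC)c(OC)c(Br)c1[C@H]1OCC2=CCC[C@H](C=O)[C@@H]2[C@H]1OCOC
F4 | step 12 | hydroxy Weinreb amide from 16 (C20 N‑methoxy‑N‑methylamide, 7‑OH) | COc1c(C(C)C)c(OC)c(OC)c(Br)c1[C@@H](O)[C@H](OCOC)[C@@H]1C(C(=O)N(C)OC)=CCC[C@]1(C)COCOC
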